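**Retrosynthetic overview**

1. The oxepane (C1–C2–C3–O–C16–C15–C14) is closed last by forming O–C3. The enabling feature is the vicinal, anti C3–O(ether)/C4–O(ester) pair on the oxonane: it is the trace of a cis-3,4-epoxide opened at C3 by the C16 hydroxyl (7-exo), as in the presumed biosynthesis.
2. The key step turns tricyclic hydroxy-triene 28 into the tetracycle by double epoxidation (C3=C4 and C11=C12) and acid-triggered oxacyclisation. The surviving 11,12-epoxide then gives the C11 carbinol by hydride opening, followed by C4 octanoylation and C6 desilylation.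
3. The cyclohexene and tetrahydrofuran rings form together by an intramolecular Diels–Alder reaction across the oxonene (diene on C9, enone on C2). C15 comes from hydroboration of the derived isopropenyl group.
4. The oxonene comes from ring-closing metathesis forming the Z C3=C4 bond of an ether assembled by Williamson etherification and a glycolate aldol on a C4–C10 alcohol (asymmetric allylboration, epoxide opening).
5. Ring order: oxonane (step 11), then cyclohexene plus tetrahydrofuran (step 17), then oxepane (step 20).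

Key step: step 20

Remark: locants follow the target skeleton (C1/C10 ring fusion, C2/C9 ether carbons, C3 with methyl C18, C7 with methylene C19, C11 with methyl C20, C15 with methyl C17, C16 the OCH2 carbon); the target is (1S,2S,3S,4R,6R,9S,10R,11S,14S,15R).
Assumption: 2-bromoacrolein, (S)-glycidyl 4-methoxybenzyl ether, (+)-Ipc2BOMe and the two stabilised phosphoranes are taken as purchasable.

**Route**

Step 1
Reactants: 1 2-bromoacrolein
Product: 3 (R)-2-bromohexa-1,5-dien-3-ol, via borinic ester 2 (not isolated)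
Conditions: (+)-Ipc2BOMe, allylMgBr, Et2O, 0 °C; then 1, −78 °C; then NaOH, H2O2
Reagents that add atoms: allylmagnesium bromide (C=CC[Mg]Br)
Why: Brown asymmetric allylboration through a chair six-membered transition state; the reagent derived from (−)-α-pinene should deliver the allyl group to the aldehyde face that gives the (R)-carbinol, the future C6.

Step 2
Reactants: 3 (R)-2-bromohexa-1,5-dien-3-ol
Product: 4 (R)-2-bromo-3-(tert-butyldimethylsilyloxy)hexa-1,5-diene
Conditions: TBSCl, imidazole, DMF, rt
Reagents that add atoms: tert-butyldimethylsilyl chloride (CC(C)(C)[Si](C)(C)Cl)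
Why: Routine silylation of a secondary allylic alcohol; this ether is carried to the last step.

Step 3
Reactants: 4 (R)-2-bromo-3-(tert-butyldimethylsilyloxy)hexa-1,5-diene; 5 (S)-glycidyl 4-methoxybenzyl ether
Product: 7 (2S,5R)-5-(tert-butyldimethylsilyloxy)-1-(4-methoxybenzyloxy)-4-methyleneoct-7-en-2-ol, via vinyllithium 6 (not isolated)
Conditions: t-BuLi (2 equiv), Et2O, −78 °C; then 5, BF3·OEt2, −78 °C
Reagents that add atoms: none
Why: Bromine–lithium exchange followed by BF3-promoted SN2 opening of the epoxide at its terminal carbon forms C7–C8; holding −78 °C suppresses retro-Brook silyl migration and allene formation, and C9 is taken unchanged from 5.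

Step 4
Reactants: 7 (2S,5R)-5-(tert-butyldimethylsilyloxy)-1-(4-methoxybenzyloxy)-4-methyleneoct-7-en-2-ol
Product: 8 2-{[(2S,5R)-5-(tert-butyldimethylsilyloxy)-1-(4-methoxybenzyloxy)-4-methyleneoct-7-en-2-yl]oxy}acetic acid
Conditions: NaH, BrCH2CO2H, THF/DMF, 0 °C → rt
Reagents that add atoms: bromoacetic acid (OC(=O)CBr)
Why: Williamson etherification of the secondary alkoxide with the bromoacetate dianion builds the C9–O–C2 ether without touching C9.

Step 5
Reactants: 8 the alkoxyacetic acid; 9 (R)-4-benzyl-2-oxazolidinone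
Product: 11 (R)-4-benzyl-3-(2-alkoxyacetyl)oxazolidin-2-one, via mixed pivalic anhydride 10 (not isolated)
Conditions: PivCl, Et3N, THF, −78 → 0 °C; then lithiated 9 (n-BuLi), −78 → 0 °C
Reagents that add atoms: none
Why: Standard acylation of the lithiated auxiliary by a mixed anhydride; the (R)-auxiliary is chosen so that the next step sets C2 correctly.

Step 6
Reactants: 11 the N-glycolyl imide
Product: 13 syn-aldol adduct (R)-4-benzyl-3-[(2R,3S)-2-alkoxy-3-hydroxybutanoyl]oxazolidin-2-one, via chlorotitanium Z-enolate 12 (not isolated)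
Conditions: TiCl4, i-Pr2NEt, N-methylpyrrolidinone, CH2Cl2, −78 °C; then CH3CHO, −78 → −40 °C
Reagents that add atoms: acetaldehyde (CC=O)
Why: Titanium-mediated Evans-type syn glycolate aldol in which the Z enolate reacts on the face opposite the benzyl group and so sets C2; the C3 carbinol configuration is irrelevant because it is oxidised in step 9.

Step 7
Reactants: 13 the syn-aldol adduct
Product: 14 acyclic 1,3-diol (C1 primary and C3 secondary hydroxyl)
Conditions: LiBH4, MeOH (1 equiv), Et2O, 0 °C
Reagents that add atoms: none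
Why: Reductive cleavage of the imide gives the C1 primary alcohol and returns the auxiliary; silyl and PMB ethers and alkenes are inert.

Step 8
Reactants: 14 the 1,3-diol
Product: 15 C1 triethylsilyl ether
Conditions: Et3SiCl, imidazole, CH2Cl2, −78 °C
Reagents that add atoms: chlorotriethylsilane (CC[Si](Cl)(CC)CC)
Why: Kinetic silylation should discriminate cleanly between the primary and the hindered secondary hydroxyl.

Step 9
Reactants: 15 the secondary alcohol
Product: 16 C3 methyl ketone
Conditions: Dess–Martin periodinane, NaHCO3, CH2Cl2, rt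
Reagents that add atoms: none
Why: Buffered Dess–Martin oxidation gives the α-alkoxy ketone without epimerising C2.

Step 10
Reactants: 16 the methyl ketone
Product: 17 triene ether with C3 isopropenyl, C4 vinyl and C7 methylene
Conditions: Zn, CH2Br2, TiCl4, THF, 0 °C (pre-formed reagent); then 16, CH2Cl2, rt
Reagents that add atoms: dibromomethane (BrCBr)
Why: Takai–Lombardo methylenation is non-basic, so the C2 stereocentre α to the ketone and the β-silyloxy group should survive.

Step 11
Reactants: 17 the triene ether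
Product: 18 oxonene with Z C3=C4 (C2 CH2OSiEt3, C9 CH2OPMB, C6 OTBS, C7 methylene)
Conditions: second-generation Grubbs catalyst RuCl2(H2IMes)(PCy3)(=CHPh) (10 mol%), CH2Cl2 (2 mM), 40 °C
Reagents that add atoms: none
Why: Ring-closing metathesis initiates at the C4 vinyl group and closes onto the isopropenyl group; the gauche preference of the two ether C–O bonds folds the chain and the nine-membered ring enforces the Z trisubstituted alkene.

Step 12
Reactants: 18 the oxonene
Product: 19 C10 primary alcohol
Conditions: DDQ, CH2Cl2/pH 7 buffer, 0 °C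
Reagents that add atoms: none
Why: Oxidative removal of the PMB ether should be faster than any attack on the hindered allylic ring ether or the silyl ethers.

Step 13
Reactants: 19 the C10 alcohol
Product: 20 C10 aldehyde
Conditions: Dess–Martin periodinane, NaHCO3, CH2Cl2, 0 °C → rt
Reagents that add atoms: none
Why: Mild oxidation gives the α-alkoxy aldehyde without epimerising C9; it is used directly.

Step 14
Reactants: 20 the C10 aldehyde
Product: 21 (E)-enal (C10=C11 with C11 methyl, C12 aldehyde)
Conditions: Ph3P=C(CH3)CHO, toluene, 90 °C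
Reagents that add atoms: 2-(triphenylphosphoranylidene)propanal (CC(C=O)=P(c1ccccc1)(c1ccccc1)c1ccccc1)
Why: Wittig reaction of a stabilised ylide gives the E trisubstituted enal.

Step 15
Reactants: 21 the enal
Product: 22 (E)-diene (C10=C11–C12=C13)
Conditions: Ph3PCH3Br, KOt-Bu, THF, 0 °C
Reagents that add atoms: methyltriphenylphosphonium bromide (C[P+](c1ccccc1)(c1ccccc1)c1ccccc1.[Br-])
Why: Wittig methylenation of the aldehyde completes the diene without affecting the C10=C11 geometry.

Step 16
Reactants: 22 the diene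
Product: 23 C1 aldehyde
Conditions: (COCl)2, DMSO, CH2Cl2, −78 → −40 °C; then Et3N, −78 → 0 °C
Reagents that add atoms: none
Why: Swern conditions convert a primary triethylsilyl ether directly into the aldehyde (oxidative desilylation) and leave the secondary TBS ether alone; the β,γ-unsaturated α-alkoxy aldehyde is used at once.

Step 17
Reactants: 23 the C1 aldehyde
Product: 25 tricyclic methyl ketone (cyclohexene and tetrahydrofuran fused to the oxonene; C14 acetyl), via trienone 24 (not isolated)
Conditions: Ph3P=CHC(O)CH3, CH2Cl2, rt; then 40 °C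
Reagents that add atoms: 1-(triphenylphosphoranylidene)propan-2-one (CC(=O)C=P(c1ccccc1)(c1ccccc1)c1ccccc1)
Why: Wittig olefination gives the E enone, which should undergo an intramolecular Diels–Alder reaction across the C2–O–C9 tether held by the oxonene; H2 and H9 eclipse their alkenes to avoid A(1,3) strain, so both partners react on the face away from C3 and C8 (this sets C1 and C10, cis fusion), and the E dienophile places the C14 acetyl trans to C2.

Step 18
Reactants: 25 the tricyclic methyl ketone
Product: 26 tricyclic tetraene with C14 isopropenyl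
Conditions: Ph3PCH3Br, KOt-Bu, THF, 0 °C → rt
Reagents that add atoms: methyltriphenylphosphonium bromide (C[P+](c1ccccc1)(c1ccccc1)c1ccccc1.[Br-])
Why: Wittig methylenation of the acetyl group; C14 is already in its more stable equatorial arrangement, so enolisation should not change it.

Step 19
Reactants: 26 the isopropenyl compound
Product: 28 (15R)-C16 primary alcohol (hydroxy-triene), via alkylborane 27 (not isolated)
Conditions: 9-BBN (1.2 equiv), THF, 0 °C → rt; then NaOH, H2O2, 0 °C
Reagents that add atoms: hydrogen peroxide (OO)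
Why: Hydroboration–oxidation in which the bulky borane should add only to the isopropenyl group (the C7 methylene is flanked by the silyloxy-bearing C6 and inductively deactivated, the trisubstituted alkenes are slower still), attacking anti to the larger C1 branch in the conformer with H14 eclipsing the alkene, which gives 15R.

Step 20
Reactants: 28 the hydroxy-triene
Product: 30 tetracyclic 11,12-epoxy-4-ol (oxepane closed), via bis-epoxide 29 (not isolated)
Conditions: m-CPBA (2.2 equiv), CH2Cl2, 0 °C; then CSA (10 mol%), 0 °C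
Reagents that add atoms: 3-chloroperbenzoic acid (OOC(=O)c1cccc(Cl)c1)
Why: m-CPBA should epoxidise only the two trisubstituted alkenes (the C7=C19 methylene is 1,1-disubstituted and deactivated by the allylic silyloxy group) to give 29, and acid then triggers an SN2-like opening of the 3,4-epoxide at its tertiary carbon C3 by the C16 hydroxyl, the epoxy-alcohol oxacyclisation long used for oxepanes and the counterpart of the presumed biosynthetic ether formation. The oxepane closes in the 7-exo-tet mode (8-endo attack at C4 is disfavoured by ring size and by the Markovnikov bias) with inversion at C3 and retention at C4, so the tetrasubstituted C3 and the free C4 carbinol are set together and anti. Their absolute sense is fixed in the epoxidation: in the A(1,3)-minimised conformer H2 eclipses the Z alkene and the ring C2–O bond stands over one face, so the peracid adds to the other, exo face, giving the (3R,4R)-epoxide whose C3–O bond can become antiperiplanar to the C16 oxygen arriving from the C1 side. At C11=C12 the peracid adds to the convex face, anti to the axial C10–C9 bond, and this sets C11. The step needs chemoselectivity between the two epoxides, which is secured because only the 3,4-epoxide has a hydroxyl that can reach its rear side, so catalytic CSA at 0 °C should leave the 11,12-epoxide intact.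

Step 21
Reactants: 30 the epoxy alcohol
Product: 31 4,11-diol
Conditions: LiEt3BH, THF, 0 °C → rt
Reagents that add atoms: none
Why: SN2 hydride opening of the trisubstituted epoxide at the secondary carbon C12 leaves the tertiary C11–O bond untouched, so the C11 carbinol keeps the configuration set in step 20.

Step 22
Reactants: 31 the diol
Product: 32 C4 octanoate with C6 OTBS
Conditions: octanoyl chloride, pyridine, DMAP (cat.), CH2Cl2, 0 °C
Reagents that add atoms: octanoyl chloride (CCCCCCCC(=O)Cl)
Why: DMAP-catalysed acylation esterifies the secondary C4 hydroxyl while the tertiary C11 hydroxyl does not react.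

Step 23
Reactants: 32 the silyl ether
Product: 33 target
Conditions: HF·pyridine, pyridine, THF, 0 °C → rt
Reagents that add atoms: none
Why: Buffered fluoride cleavage of the secondary TBS ether is mild enough to avoid ester migration and to spare the tertiary alcohol and the exocyclic alkene.

**Compound list**

1 | 2-bromoacrolein | C=C(Br)C=O | starting material
2 | diisopinocampheylborinic ester of 3 | C=C(Br)[C@@H](CC=C)OB([C@H]1C[C@H]2C[C@@H]([C@@H]1C)C2(C)C)[C@H]1C[C@H]2C[C@@H]([C@@H]1C)C2(C)C | intermediate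
3 | (R)-2-bromohexa-1,5-dien-3-ol | C=C(Br)[C@@H](CC=C)O | intermediate
4 | (R)-2-bromo-3-(tert-butyldimethylsilyloxy)hexa-1,5-diene | C=C(Br)[C@@H](CC=C)O[Si](C)(C)C(C)(C)C | intermediate
5 | (S)-glycidyl 4-methoxybenzyl ether | COc1ccc(COC[C@@H]2CO2)cc1 | starting material
6 | 2-lithio analogue of 4 | [Li]C(=C)[C@@H](CC=C)O[Si](C)(C)C(C)(C)C | intermediate
7 | (2S,5R)-5-(tert-butyldimethylsilyloxy)-1-(4-methoxybenzyloxy)-4-methyleneoct-7-en-2-ol | C=C(C[C@@H](COCc1ccc(OC)cc1)O)[C@@H](CC=C)O[Si](C)(C)C(C)(C)C | intermediate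
8 | O-carboxymethyl ether of 7 | C=C(C[C@@H](COCc1ccc(OC)cc1)OCC(=O)O)[C@@H](CC=C)O[Si](C)(C)C(C)(C)C | intermediate
9 | (R)-4-benzyl-2-oxazolidinone | O=C1N[C@H](Cc2ccccc2)CO1 | starting material
10 | mixed pivalic anhydride of 8 | C=C(C[C@@H](COCc1ccc(OC)cc1)OCC(=O)OC(=O)C(C)(C)C)[C@@H](CC=C)O[Si](C)(C)C(C)(C)C | intermediate
11 | (R)-4-benzyl-3-(2-alkoxyacetyl)oxazolidin-2-one (alkoxy = the oct-7-en-2-yloxy group of 7) | C=C(C[C@@H](COCc1ccc(OC)cc1)OCC(=O)N1[C@H](Cc2ccccc2)COC1=O)[C@@H](CC=C)O[Si](C)(C)C(C)(C)C | intermediate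
12 | chlorotitanium Z-enolate of 11 | C=C(C[C@@H](COCc1ccc(OC)cc1)O/C=C(\O[Ti](Cl)(Cl)Cl)N1[C@H](Cc2ccccc2)COC1=O)[C@@H](CC=C)O[Si](C)(C)C(C)(C)C | intermediate
13 | syn-aldol adduct, (2R,3S)-2-alkoxy-3-hydroxybutanoyl imide | C=C(C[C@@H](COCc1ccc(OC)cc1)O[C@@H](C(=O)N1[C@H](Cc2ccccc2)COC1=O)[C@H](C)O)[C@@H](CC=C)O[Si](C)(C)C(C)(C)C | intermediate
14 | acyclic diol (C1 and C3 hydroxyls; C2, C6, C9 as in 33) | C=C(C[C@@H](COCc1ccc(OC)cc1)O[C@@H](CO)[C@H](C)O)[C@@H](CC=C)O[Si](C)(C)C(C)(C)C | intermediate
15 | C1 triethylsilyl ether of 14 | C=C(C[C@@H](COCc1ccc(OC)cc1)O[C@@H](CO[Si](CC)(CC)CC)[C@H](C)O)[C@@H](CC=C)O[Si](C)(C)C(C)(C)C | intermediate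
16 | C3 methyl ketone | C=C(C[C@@H](COCc1ccc(OC)cc1)O[C@@H](CO[Si](CC)(CC)CC)C(C)=O)[C@@H](CC=C)O[Si](C)(C)C(C)(C)C | intermediate
17 | acyclic triene ether (C3 isopropenyl, C4 vinyl, C7 methylene) | C=C(C[C@@H](COCc1ccc(OC)cc1)O[C@@H](CO[Si](CC)(CC)CC)C(C)=C)[C@@H](CC=C)O[Si](C)(C)C(C)(C)C | intermediate
18 | oxonene, Z C3=C4, C10 OPMB, C1 OSiEt3, C6 OTBS | C=C1C[C@@H](COCc2ccc(OC)cc2)O[C@@H](CO[Si](CC)(CC)CC)/C(C)=C\C[C@H]1O[Si](C)(C)C(C)(C)C | intermediate
19 | oxonene C10 alcohol | C=C1C[C@@H](CO)O[C@@H](CO[Si](CC)(CC)CC)/C(C)=C\C[C@H]1O[Si](C)(C)C(C)(C)C | intermediate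
20 | oxonene C10 aldehyde | C=C1C[C@@H](C=O)O[C@@H](CO[Si](CC)(CC)CC)/C(C)=C\C[C@H]1O[Si](C)(C)C(C)(C)C | intermediate
21 | oxonene (E)-enal | C=C1C[C@@H](/C=C(\C)C=O)O[C@@H](CO[Si](CC)(CC)CC)/C(C)=C\C[C@H]1O[Si](C)(C)C(C)(C)C | intermediate
22 | oxonene (E)-diene | C=C1C[C@@H](/C=C(\C)C=C)O[C@@H](CO[Si](CC)(CC)CC)/C(C)=C\C[C@H]1O[Si](C)(C)C(C)(C)C | intermediate
23 | oxonene diene with C1 aldehyde | C=C1C[C@@H](/C=C(\C)C=C)O[C@@H](C=O)/C(C)=C\C[C@H]1O[Si](C)(C)C(C)(C)C | intermediate
24 | oxonene diene with (E)-enone on C2 | C=C1C[C@@H](/C=C(\C)C=C)O[C@@H](/C=C/C(C)=O)/C(C)=C\C[C@H]1O[Si](C)(C)C(C)(C)C | intermediate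
25 | tricyclic C14 methyl ketone (C3=C4, C11=C12, C7 methylene, C6 OTBS) | C=C1C[C@@H]2O[C@@H]([C@H]3[C@@H](CC=C(C)[C@H]32)C(C)=O)/C(C)=C\C[C@H]1O[Si](C)(C)C(C)(C)C | intermediate
26 | tricycle with C14 isopropenyl | C=C1C[C@@H]2O[C@@H]([C@H]3[C@@H](CC=C(C)[C@H]32)C(C)=C)/C(C)=C\C[C@H]1O[Si](C)(C)C(C)(C)C | intermediate
27 | C16 B-alkyl-9-borabicyclo[3.3.1]nonane | C=C1C[C@@H]2O[C@@H]([C@H]3[C@@H](CC=C(C)[C@H]32)[C@@H](C)CB4C5CCCC4CCC5)/C(C)=C\C[C@H]1O[Si](C)(C)C(C)(C)C | intermediate
28 | tricyclic hydroxy-triene, (15R)-C16 alcohol | C=C1C[C@@H]2O[C@@H]([C@H]3[C@@H](CC=C(C)[C@H]32)[C@@H](C)CO)/C(C)=C\C[C@H]1O[Si](C)(C)C(C)(C)C | intermediate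
29 | (3R,4R)-3,4:11,12-bis-epoxide of 28 | C=C1C[C@@H]2O[C@@H]([C@H]3[C@@H](C[C@@H]4O[C@]4(C)[C@H]32)[C@@H](C)CO)[C@]5(C)O[C@@H]5C[C@H]1O[Si](C)(C)C(C)(C)C | intermediate
30 | tetracyclic 11,12-epoxide with C4 hydroxyl and C6 OTBS | C=C1C[C@@H]2O[C@H]3[C@H]4[C@@H](C[C@@H]5O[C@]5(C)[C@H]42)[C@@H](C)CO[C@@]3(C)[C@H](O)C[C@H]1O[Si](C)(C)C(C)(C)C | intermediate
31 | tetracyclic 4,11-diol with C6 OTBS | C=C1C[C@@H]2O[C@H]3[C@H]4[C@@H](CC[C@](C)(O)[C@H]42)[C@@H](C)CO[C@@]3(C)[C@H](O)C[C@H]1O[Si](C)(C)C(C)(C)C | intermediate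
32 | C4 octanoate with C6 OTBS | C=C1C[C@@H]2O[C@H]3[C@H]4[C@@H](CC[C@](C)(O)[C@H]42)[C@@H](C)CO[C@@]3(C)[C@H](OC(=O)CCCCCCC)C[C@H]1O[Si](C)(C)C(C)(C)C | intermediate
33 | CNP0398453.2 | C=C1C[C@@H]2O[C@H]3[C@H]4[C@@H](CC[C@](C)(O)[C@H]42)[C@@H](C)CO[C@@]3(C)[C@H](OC(=O)CCCCCCC)C[C@H]1O | target

**Step count and risks**

Total step count: 23. Longest linear sequence: 23 steps (from 1).

Steps most likely to fail:

Step 20 (key step). The facial selectivity of the C3=C4 epoxidation may be low or reversed; the epoxide oxygen would then lie on the side of the C16 tether and could not be displaced from the rear. The fallback uses that same facial preference and closes the ring through O–C16 instead. It sets out from 28: OsO4 (cat.), NMO, acetone/water, 0 °C should dihydroxylate the strained Z ring alkene first and give the 3,4-syn-diol F1, which has the correct C3 carbinol. Tf2O, 2,6-lutidine, CH2Cl2, −78 → 0 °C then triflates the primary C16 hydroxyl, and the tertiary C3 hydroxyl displaces it to give the oxepane with the epimeric C4 carbinol F2. m-CPBA epoxidises the remaining trisubstituted alkene to the 11,12-epoxide F3, and LiEt3BH gives the 4-epi-diol F4. A Mitsunobu esterification with octanoic acid (PPh3, DIAD, toluene) inverts C4 and comes back to the route at 32.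

Step 19. Discrimination between the two 1,1-disubstituted alkenes may be incomplete and the facial bias at C15 weak. The fallback replaces substrate-controlled hydroboration by a hydroxyl-directed, catalyst-controlled hydrogenation and sets out from 25. KHMDS, PhNTf2, THF, −78 °C gives the kinetic enol triflate F5. Pd(OAc)2, PPh3, CO, MeOH, Et3N, DMF gives the 2-substituted methyl acrylate F6, and i-Bu2AlH, CH2Cl2, −78 °C gives the allylic alcohol F7. Hydrogenation with [Rh(nbd)((R)-BINAP)]BF4 under H2 in CH2Cl2 reduces only the alkene bound through the free hydroxyl and sets C15 under ligand control, returning to 28.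

Step 11. Initiation and closure at the hindered isopropenyl group may be slow, so that cross-metathesis oligomers dominate. The fallback is a relay ring-closing metathesis and sets out from 16. A Wittig reaction with hex-5-enylidenetriphenylphosphorane (from the phosphonium bromide and KHMDS, THF, −78 °C) gives the relay triene F8. With the same ruthenium catalyst, loading occurs at the unhindered terminal alkene, cyclopentene is expelled and the metal is delivered to C3, from where closure onto the C4 vinyl group comes back to 18.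

Further compounds
F1 | step 20 | 16-hydroxy 3,4-syn-diol (C3 as in 33, C4 epimeric) | C=C1C[C@@H]2O[C@@H]([C@H]3[C@@H](CC=C(C)[C@H]32)[C@@H](C)CO)[C@@](C)(O)[C@@H](O)C[C@H]1O[Si](C)(C)C(C)(C)C
F2 | step 20 | oxepane with 4-epi carbinol and C11=C12 alkene | C=C1C[C@@H]2O[C@H]3[C@H]4[C@@H](CC=C(C)[C@H]42)[C@@H](C)CO[C@@]3(C)[C@@H](O)C[C@H]1O[Si](C)(C)C(C)(C)C
F3 | step 20 | 11,12-epoxide of F2 | C=C1C[C@@H]2O[C@H]3[C@H]4[C@@H](C[C@@H]5O[C@]5(C)[C@H]42)[C@@H](C)CO[C@@]3(C)[C@@H](O)C[C@H]1O[Si](C)(C)C(C)(C)C
F4 | step 20 | 4-epi-31 | C=C1C[C@@H]2O[C@H]3[C@H]4[C@@H](CC[C@](C)(O)[C@H]42)[C@@H](C)CO[C@@]3(C)[C@@H](O)C[C@H]1O[Si](C)(C)C(C)(C)C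
F5 | step 19 | enol triflate of 25 | C=C1C[C@@H]2O[C@@H]([C@H]3[C@@H](CC=C(C)[C@H]32)C(=C)OS(=O)(=O)C(F)(F)F)/C(C)=C\C[C@H]1O[Si](C)(C)C(C)(C)C
F6 | step 19 | methyl acrylate bearing the tricycle at its 2-position (C14) | C=C1C[C@@H]2O[C@@H]([C@H]3[C@@H](CC=C(C)[C@H]32)C(=C)C(=O)OC)/C(C)=C\C[C@H]1O[Si](C)(C)C(C)(C)C
F7 | step 19 | 2-substituted allylic alcohol (C15=C17, C16 OH) | C=C1C[C@@H]2O[C@@H]([C@H]3[C@@H](CC=C(C)[C@H]32)C(=C)CO)/C(C)=C\C[C@H]1O[Si](C)(C)C(C)(C)C
F8 | step 11 | relay triene (hex-5-enylidene in place of the C3 methylene of 17) | C=C(C[C@@H](COCc1ccc(OC)cc1)O[C@@H](CO[Si](CC)(CC)CC)/C(C)=C\CCCC=C)[C@@H](CC=C)O[Si](C)(C)C(C)(C)C
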